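**Structural features**

The target, 2-(4-hydroxybenzyl)-3-[2-(2-hydroxyphenyl)ethyl]-5-methoxyphenol, has three benzene rings that are not fused but joined through sp3 carbon only: the central ring A carries at C1 a CH2CH2 chain to ring B (2-hydroxyphenyl, a bibenzyl) and at C2 a CH2 bridge to ring C (4-hydroxyphenyl, a diarylmethane). Ring A is numbered here C1 (chain), C2 (benzyl), C3 (OH), C4 (H), C5 (OMe), C6 (H); it is a resorcinol whose two meta oxygens are differentiated, free OH at C3 and methyl ether at C5. There is no stereocentre and no stereogenic double bond, so the molecule is achiral. The fragile features are the three free phenols on electron-rich rings (oxidation, O- versus C-alkylation) and the 4-hydroxybenzyl unit, which ionises to a para-quinone methide under acid or oxidant. The real difficulty is regiochemical: C1, C2 and C3 are contiguous, the benzyl carbon sits at C2, the most hindered position of ring A, while C4 and C6 are equally activated by both oxygens, and the oxygen next to the benzyl group must stay free while the remote one is methylated. The key step exploits the C3(OH)–C4(H)–C5(OMe) triad and the adjacent carbon substituents at C1/C2: ring A is not substituted but assembled, C4–C5 coming from an alkoxyalkyne and C3, C6, C1, C2 from a cyclobutenone, so that every substituent position and the OH/OMe differentiation are fixed by connectivity. In one sentence, ring A is made by a thermal Danheiser benzannulation of cyclobutenone 12 with methoxyacetylene 16, which does not describe the olefination/Friedel–Crafts route that would normally be drawn first.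

**Logic of the disconnections**

22 to 21. The two O–CH2Ph bonds on the ring-B and ring-C oxygens are cut. These phenols must be masked through ketene, organomagnesium and thermal steps, and a benzyl ether can be removed by hydrogenolysis without touching the C5 methyl ether. The gain is a single kind of protecting group, with the C3–OH never protected because it is born free in the key step. The forward step must not cleave the diarylmethane or bibenzyl C–C bonds.

21 to 12 and 16 (key disconnection). Ring A is cut at C3–C4 and C5–C6; C4 and C5 with its OMe leave as 16, and C3, C6, C1 and C2 contract to the four-membered ring of 12 (C2–C3 is broken and re-formed in the forward direction). This is the cut that turns the regiochemical problem into connectivity: the carbonyl carbon of 12 becomes C3–OH, its C4 substituent ends ortho to that OH, its C3 substituent meta, and the OMe arrives with 16. The gain is that a tetrasubstituted, oxygen-differentiated arene becomes a disubstituted four-membered ring plus a two-carbon alkyne, joined convergently. The forward step needs a regioselective [2+2] of the ketene derived from 12 with 16, and no free OH or NH in 12.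

12 to 5 and 9. The bond from cyclobutene C3 to the chain CH2 is cut. 5 is a vinylogous ester, so 1,2-addition of the organomagnesium 10 derived from 9, followed by hydrolytic carbonyl transposition, delivers the chain at C3 and leaves the benzyl group at C4. The gain is that the ring-B arm is separated from the four-membered ring. The forward step needs 1,2-selectivity and a mild acid work-up.

5 to 2 and 3. The four-membered ring is cut across C1–C2 and C3–C4, a ketene/ynol ether [2+2] in the forward sense, via 4. The gain is two acyclic pieces, one of them commercial. The forward step must intercept the monosubstituted ketene 4 before it dimerises.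

2 to 1. The C–Cl bond is cut; 1 is commercial and already carries the ring-C benzyl ether.

9 to 8 to 6 and 7. The C–Br bond and then the O–benzyl bond are cut, leading to commercial 6 and 7. The forward O-alkylation must select the phenol over the primary alcohol.

16 to 13. Two eliminations (methanol, then HCl) are reversed; 13 is a commercial bulk chemical, so 16 need not be bought.

**Other disconnections considered**

Alternative 1: the route that comes to mind first. The C2–CH2 bond of ring A is cut last. The bibenzyl 3-[2-(2-hydroxyphenyl)ethyl]-5-methoxyphenol A1 would be made by Wittig olefination and hydrogenation, then benzylated under acid with 4-hydroxybenzyl alcohol A2 through para-quinone methide A3, which is also the presumed biosynthetic step. It is short, but A1 has three ring-A positions (C2, C4, C6) activated by both oxygens, and C2 is the most hindered of them. Ring B is also nucleophilic ortho and para to its OH, and A3 tends to oligomerise and over-benzylate. The defining difficulty would be left to a separation, whereas the chosen plan fixes it by connectivity.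

Alternative 2: aromatisation of an alkylated cyclohexenone. The C2–CH2 bond is cut on a non-aromatic ring: Stork–Danheiser alpha-prime alkylation of 5-{2-[2-(benzyloxy)phenyl]ethyl}-3-methoxycyclohex-2-en-1-one A4 with 4-(benzyloxy)benzyl bromide A6 would give 6-[4-(benzyloxy)benzyl]-5-{2-[2-(benzyloxy)phenyl]ethyl}-3-methoxycyclohex-2-en-1-one A5, and dehydrogenation would give 21. Regiochemistry is also fixed by connectivity here (ketone to C3–OH, enol ether to C5–OMe). However, A4 needs about four steps (Michael–Claisen, decarboxylation, enol ether formation), and the dehydrogenation of A5 has to be carried out in the presence of three benzylic CH2 groups and two benzyl ethers. The sequence is linear and roughly eight steps in its longest line, against five for the chosen plan.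

Alternative 3: decarboxylative union of two electrophiles. The C1–CH2 bond (ring A to chain) is cut: nickel-catalysed, electrochemically driven decarboxylative arylation of the redox-active ester 1,3-dioxoisoindolin-2-yl 3-[2-(benzyloxy)phenyl]propanoate A8 with 1-(benzyloxy)-2-[4-(benzyloxy)benzyl]-3-bromo-5-methoxybenzene A7. The coupling itself is plausible, but it forms the least problematic bond of ring A. A7 still contains the contiguous bromine/benzyl/oxygen pattern and the OH/OMe differentiation, so the regiochemical problem is only moved one compound back and the step count rises.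

Key step: step 7

Assumption: the SMILES contains no stereocentre and no stereogenic double bond, so the request for a single enantiomer is met by the achiral compound itself, and racemic intermediates are acceptable. Methoxyacetylene is not treated as a catalogue item and is made in step 6.

**Route**

Step 1
Reactants: 1 3-[4-(benzyloxy)phenyl]propanoic acid
Product: 2 3-[4-(benzyloxy)phenyl]propanoyl chloride
Conditions: (COCl)2, cat. DMF, CH2Cl2, 0 °C to rt; volatiles removed
Reagents that add atoms: oxalyl chloride, ClC(=O)C(=O)Cl
Why: Acyl chloride formation through the chloroiminium (Vilsmeier-type) catalyst; the aryl benzyl ether is inert and the by-products are gases.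

Step 2
Reactants: 2 3-[4-(benzyloxy)phenyl]propanoyl chloride; 3 ethoxyacetylene
Product: 5 4-[4-(benzyloxy)benzyl]-3-ethoxycyclobut-2-en-1-one (racemic), via [4-(benzyloxy)benzyl]ketene 4 (not isolated)
Conditions: 3 (3 equiv, hexanes solution), Et3N (1.2 equiv, slow addition), Et2O, 0 °C to rt
Reagents that add atoms: none
Why: Dehydrochlorination gives ketene 4, which is trapped in a ketene/ynol ether [2+2] cycloaddition; the nucleophilic CH carbon of 3 bonds to the ketene carbonyl carbon, so the ethoxy group ends at C3 and the benzyl group at C4. Slow base addition and excess 3 keep the ketene concentration low against dimerisation.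

Step 3
Reactants: 6 2-(2-hydroxyphenyl)ethanol; 7 benzyl bromide
Product: 8 2-[2-(benzyloxy)phenyl]ethanol
Conditions: K2CO3, acetone, reflux
Reagents that add atoms: none
Why: Williamson ether synthesis; carbonate deprotonates only the phenol, so the primary alcohol is left free.

Step 4
Reactants: 8 2-[2-(benzyloxy)phenyl]ethanol
Product: 9 1-(benzyloxy)-2-(2-bromoethyl)benzene
Conditions: CBr4, PPh3, CH2Cl2, 0 °C to rt
Reagents that add atoms: carbon tetrabromide, BrC(Br)(Br)Br
Why: Appel reaction; SN2 displacement of the alkoxyphosphonium at a primary carbon, neutral conditions that leave the benzyl ether untouched.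

Step 5
Reactants: 9 1-(benzyloxy)-2-(2-bromoethyl)benzene; 5 4-[4-(benzyloxy)benzyl]-3-ethoxycyclobut-2-en-1-one
Product: 12 4-[4-(benzyloxy)benzyl]-3-{2-[2-(benzyloxy)phenyl]ethyl}cyclobut-2-en-1-one (racemic), via Grignard reagent 10 (not isolated), via bromomagnesium cyclobutenolate adduct 11 (not isolated)
Conditions: Mg, THF, rt to 40 °C; then 5, THF, −78 to 0 °C; then 1 M HCl, 0 °C to rt
Reagents that add atoms: water, O
Why: 1,2-Addition of a Grignard reagent to a vinylogous ester followed by acid-mediated hydrolytic carbonyl transposition (ionisation of the tertiary allylic alcohol, water capture at the ethoxy-bearing carbon, loss of ethanol). The chain ends at C3 and the benzyl group stays at C4 next to the new carbonyl; enolisation of 5 at C4 would give an antiaromatic cyclobutadienolate and should not compete.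

Step 6
Reactants: 13 chloroacetaldehyde dimethyl acetal
Product: 16 methoxyacetylene, via 2-chlorovinyl methyl ether 14 (not isolated), via sodium methoxyacetylide 15 (not isolated)
Conditions: NaNH2 (3.1 equiv), liq. NH3, −33 °C; NH3 evaporated; sat. aq. NaCl, −60 °C to rt; distilled (bp about 23 °C) into toluene at −78 °C
Reagents that add atoms: none
Why: Double base-induced elimination (methanol, then HCl) with the third equivalent of amide holding the product as its acetylide until the aqueous quench, the standard preparation of 1-alkoxyalkynes from chloroacetal; the product is kept as a cold toluene stock solution.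

Step 7
Reactants: 12 4-[4-(benzyloxy)benzyl]-3-{2-[2-(benzyloxy)phenyl]ethyl}cyclobut-2-en-1-one; 16 methoxyacetylene
Product: 21 2-[4-(benzyloxy)benzyl]-3-{2-[2-(benzyloxy)phenyl]ethyl}-5-methoxyphenol, via vinylketene 17 (not isolated), via 4-alkenyl-3-methoxycyclobutenone 18 (not isolated), via dienylketene 19 (not isolated), via cyclohexa-2,4-dienone 20 (not isolated)
Conditions: 16 (3 equiv, toluene solution), toluene, sealed tube, 80 °C then 120 °C
Reagents that add atoms: none
Why: This is a Danheiser benzannulation, the thermal aromatic annulation of a cyclobutenone with an alkoxyalkyne: heating opens 12 by reversible 4π-conrotatory cleavage of its C1–C4 bond to vinylketene 17, the C4 benzyl group rotating outward. The nucleophilic CH carbon of 16 attacks the ketene carbonyl carbon and the OMe-bearing carbon bonds to the former C2 of 12, a regioselective ketene/ynol ether [2+2] that gives 18 and creates the ring-A bonds C3–C4 and C5–C6. 18 opens in a second reversible 4π step to dienylketene 19, whose isomer with the alkene arm cis to the ketene closes ring A at C2–C3 by a thermal disrotatory 6π electrocyclisation (a six-membered carbocycle, the only ring closed) to give 20. Tautomerisation of 20 to phenol 21 is irreversible and pulls all the preceding equilibria forward. No stereocentre is formed in 21; the stereocentres of 12, 18 and 20 vanish on aromatisation, so racemic 12 suffices. The selectivity needed is regiochemical and is secured by connectivity and polarity: the carbonyl of 12 becomes C3–OH, its C4 substituent ends ortho to that OH, its C3 substituent meta, and the polarisation of the ynol ether places OMe at C5 with C4–H between the two oxygens. Outward torquoselectivity at C4 keeps the benzylic CH2 trans to the ketene, which disfavours a [1,5]-hydrogen shift to a dienal and puts H, not the benzyl group, inside the 6π transition state. Both benzyl ethers are inert and 12 carries no OH or NH that could trap a ketene.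

Step 8
Reactants: 21 2-[4-(benzyloxy)benzyl]-3-{2-[2-(benzyloxy)phenyl]ethyl}-5-methoxyphenol
Product: 22 2-(4-hydroxybenzyl)-3-[2-(2-hydroxyphenyl)ethyl]-5-methoxyphenol
Conditions: H2 (1 atm), 10% Pd/C, EtOAc–MeOH, rt
Reagents that add atoms: none
Why: Catalytic hydrogenolysis of the two aryl benzyl ethers; the aryl methyl ether and the diarylmethane and bibenzyl C–C bonds are not cleaved under these conditions, and there is no stereocentre to disturb.

**Compound list**

1 | 3-[4-(benzyloxy)phenyl]propanoic acid | OC(=O)CCc1ccc(OCc2ccccc2)cc1 | starting material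
2 | 3-[4-(benzyloxy)phenyl]propanoyl chloride | ClC(=O)CCc1ccc(OCc2ccccc2)cc1 | intermediate
3 | ethoxyacetylene (ethoxyethyne) | CCOC#C | starting material
4 | [4-(benzyloxy)benzyl]ketene, 3-[4-(benzyloxy)phenyl]prop-1-en-1-one (not isolated) | O=C=CCc1ccc(OCc2ccccc2)cc1 | intermediate
5 | 4-[4-(benzyloxy)benzyl]-3-ethoxycyclobut-2-en-1-one (racemic) | CCOC1=CC(=O)C1Cc1ccc(OCc2ccccc2)cc1 | intermediate
6 | 2-(2-hydroxyphenyl)ethanol | OCCc1ccccc1O | starting material
7 | benzyl bromide | BrCc1ccccc1 | starting material
8 | 2-[2-(benzyloxy)phenyl]ethanol | OCCc1ccccc1OCc1ccccc1 | intermediate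
9 | 1-(benzyloxy)-2-(2-bromoethyl)benzene | BrCCc1ccccc1OCc1ccccc1 | intermediate
10 | {2-[2-(benzyloxy)phenyl]ethyl}magnesium bromide (not isolated) | Br[Mg]CCc1ccccc1OCc1ccccc1 | intermediate
11 | bromomagnesium 4-[4-(benzyloxy)benzyl]-1-{2-[2-(benzyloxy)phenyl]ethyl}-3-ethoxycyclobut-2-en-1-olate (diastereomer mixture, not isolated) | CCOC1=CC(O[Mg]Br)(CCc2ccccc2OCc2ccccc2)C1Cc1ccc(OCc2ccccc2)cc1 | intermediate
12 | 4-[4-(benzyloxy)benzyl]-3-{2-[2-(benzyloxy)phenyl]ethyl}cyclobut-2-en-1-one (racemic) | O=C1C=C(CCc2ccccc2OCc2ccccc2)C1Cc1ccc(OCc2ccccc2)cc1 | intermediate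
13 | chloroacetaldehyde dimethyl acetal (2-chloro-1,1-dimethoxyethane) | COC(CCl)OC | starting material
14 | 2-chlorovinyl methyl ether, E/Z mixture (not isolated) | COC=CCl | intermediate
15 | sodium methoxyacetylide (not isolated) | [Na+].[C-]#COC | intermediate
16 | methoxyacetylene (methoxyethyne) | COC#C | intermediate
17 | (3E)-5-[4-(benzyloxy)phenyl]-3-{2-[2-(benzyloxy)phenyl]ethyl}penta-1,3-dien-1-one (vinylketene, not isolated) | O=C=C/C(CCc1ccccc1OCc1ccccc1)=C/Cc1ccc(OCc2ccccc2)cc1 | intermediate
18 | 4-{(2E)-1-[4-(benzyloxy)phenyl]-5-[2-(benzyloxy)phenyl]pent-2-en-3-yl}-3-methoxycyclobut-2-en-1-one (racemic, not isolated) | COC1=CC(=O)C1/C(CCc1ccccc1OCc1ccccc1)=C/Cc1ccc(OCc2ccccc2)cc1 | intermediate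
19 | (3E,5E)-7-[4-(benzyloxy)phenyl]-5-{2-[2-(benzyloxy)phenyl]ethyl}-3-methoxyhepta-1,3,5-trien-1-one (dienylketene, not isolated) | O=C=C/C(OC)=C\C(CCc1ccccc1OCc1ccccc1)=C\Cc1ccc(OCc2ccccc2)cc1 | intermediate
20 | 6-[4-(benzyloxy)benzyl]-5-{2-[2-(benzyloxy)phenyl]ethyl}-3-methoxycyclohexa-2,4-dien-1-one (racemic, not isolated) | COC1=CC(=O)C(Cc2ccc(OCc3ccccc3)cc2)C(CCc2ccccc2OCc2ccccc2)=C1 | intermediate
21 | 2-[4-(benzyloxy)benzyl]-3-{2-[2-(benzyloxy)phenyl]ethyl}-5-methoxyphenol | COc1cc(O)c(Cc2ccc(OCc3ccccc3)cc2)c(CCc2ccccc2OCc2ccccc2)c1 | intermediate
22 | 2-(4-hydroxybenzyl)-3-[2-(2-hydroxyphenyl)ethyl]-5-methoxyphenol (achiral) | COc1cc(O)c(Cc2ccc(O)cc2)c(CCc2ccccc2O)c1 | target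

**Step count and risk**

Total step count: 8. Longest linear sequence: 5 steps (1 to 2 to 5 to 12 to 21 to 22; the branch 6 to 8 to 9 to 12 to 21 to 22 is equally long).

Least certain steps:

Step 7 (key step). Three processes could erode it:
- Loss or polymerisation of the volatile alkyne 16 before it intercepts the vinylketene, which would leave 17 to dimerise.
- Leakage through inward rotation of the C4 substituent, followed by a [1,5]-hydrogen shift to a conjugated dienal.
- Acylation of the product phenol by ketene intermediates; this would be reversed by brief K2CO3/MeOH treatment of the crude product.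

The fallback buys ring A instead of building it; it sets out from 7 and returns to the route at 22. Commercial methyl 2-hydroxy-4-methoxy-6-methylbenzoate would be O-benzylated with 7 (K2CO3, DMF) to methyl 2-(benzyloxy)-4-methoxy-6-methylbenzoate F1. Lateral lithiation of its ring methyl group (LDA, THF, −78 °C) and alkylation with commercial 2-(benzyloxy)benzyl bromide should give methyl 2-(benzyloxy)-6-{2-[2-(benzyloxy)phenyl]ethyl}-4-methoxybenzoate F2. LiAlH4 reduction would give (2-(benzyloxy)-6-{2-[2-(benzyloxy)phenyl]ethyl}-4-methoxyphenyl)methanol F3. MsCl/Et3N in CH2Cl2 would convert this into 1-(benzyloxy)-3-{2-[2-(benzyloxy)phenyl]ethyl}-2-(chloromethyl)-5-methoxybenzene F4, used crude in a benzylic Suzuki–Miyaura coupling with 4-(benzyloxy)phenylboronic acid (Pd(PPh3)4, K2CO3, dioxane–water, 80 °C). This should give 1-(benzyloxy)-2-[4-(benzyloxy)benzyl]-3-{2-[2-(benzyloxy)phenyl]ethyl}-5-methoxybenzene F5, and hydrogenolysis under the conditions of step 8 gives 22.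

Step 2. Dimerisation of the monosubstituted ketene 4, or its diversion through acylammonium enolates, could outrun the [2+2] with 3, and the vinylogous ester could hydrolyse on isolation. The fallback replaces the ketene by a keteniminium ion; it sets out from 2 and 9 and returns at 12, so it also bypasses step 5. 2 and dimethylamine would give 3-[4-(benzyloxy)phenyl]-N,N-dimethylpropanamide F6. 9 and lithium acetylide–ethylenediamine complex (DMSO, rt) would give 1-(benzyloxy)-2-(but-3-yn-1-yl)benzene F7. Activation of F6 with Tf2O and 2,4,6-collidine in 1,2-dichloroethane would give the keteniminium triflate F8, which should add to F7 in a Ghosez-type [2+2] (the terminal alkyne carbon bonding to the iminium carbon) to the cyclobuteniminium triflate F9. Hydrolysis with aqueous NaHCO3 gives 12.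

Step 5. Wurtz-type homocoupling during magnesium insertion into the 2-arylethyl bromide, and acid-promoted ring opening of the strained adduct during the hydrolytic transposition, are the likely losses. The fallback uses a halide-free nucleophile; it sets out from 5 and returns at 12. Reductive opening of commercial 2,3-dihydrobenzofuran (Li, cat. 4,4'-di-tert-butylbiphenyl, THF, 0 °C) should give lithium 2-(2-lithioethyl)phenolate F10. Addition to 5 at −78 °C and work-up with 1 M HCl would give 4-[4-(benzyloxy)benzyl]-3-[2-(2-hydroxyphenyl)ethyl]cyclobut-2-en-1-one F11. O-Benzylation with 7 (K2CO3, acetone, rt) gives 12.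

**Further compounds**

F1 | step 7 | methyl 2-(benzyloxy)-4-methoxy-6-methylbenzoate | COC(=O)c1c(C)cc(OC)cc1OCc1ccccc1
F2 | step 7 | methyl 2-(benzyloxy)-6-{2-[2-(benzyloxy)phenyl]ethyl}-4-methoxybenzoate | COC(=O)c1c(CCc2ccccc2OCc2ccccc2)cc(OC)cc1OCc1ccccc1
F3 | step 7 | (2-(benzyloxy)-6-{2-[2-(benzyloxy)phenyl]ethyl}-4-methoxyphenyl)methanol | OCc1c(CCc2ccccc2OCc2ccccc2)cc(OC)cc1OCc1ccccc1
F4 | step 7 | 1-(benzyloxy)-3-{2-[2-(benzyloxy)phenyl]ethyl}-2-(chloromethyl)-5-methoxybenzene | ClCc1c(CCc2ccccc2OCc2ccccc2)cc(OC)cc1OCc1ccccc1
F5 | step 7 | 1-(benzyloxy)-2-[4-(benzyloxy)benzyl]-3-{2-[2-(benzyloxy)phenyl]ethyl}-5-methoxybenzene | COc1cc(OCc2ccccc2)c(Cc2ccc(OCc3ccccc3)cc2)c(CCc2ccccc2OCc2ccccc2)c1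
F6 | step 2 | 3-[4-(benzyloxy)phenyl]-N,N-dimethylpropanamide | CN(C)C(=O)CCc1ccc(OCc2ccccc2)cc1
F7 | step 2 | 1-(benzyloxy)-2-(but-3-yn-1-yl)benzene | C#CCCc1ccccc1OCc1ccccc1
F8 | step 2 | N-{3-[4-(benzyloxy)phenyl]prop-1-en-1-ylidene}-N-methylmethanaminium triflate (keteniminium salt) | C[N+](C)=C=CCc1ccc(OCc2ccccc2)cc1.[O-]S(=O)(=O)C(F)(F)F
F9 | step 2 | N-(4-[4-(benzyloxy)benzyl]-3-{2-[2-(benzyloxy)phenyl]ethyl}cyclobut-2-en-1-ylidene)-N-methylmethanaminium triflate (racemic) | C[N+](C)=C1C=C(CCc2ccccc2OCc2ccccc2)C1Cc1ccc(OCc2ccccc2)cc1.[O-]S(=O)(=O)C(F)(F)F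
F10 | step 5 | lithium 2-(2-lithioethyl)phenolate | [Li]CCc1ccccc1O[Li]
F11 | step 5 | 4-[4-(benzyloxy)benzyl]-3-[2-(2-hydroxyphenyl)ethyl]cyclobut-2-en-1-one (racemic) | O=C1C=C(CCc2ccccc2O)C1Cc1ccc(OCc2ccccc2)cc1
A1 | alternative 1 | 3-[2-(2-hydroxyphenyl)ethyl]-5-methoxyphenol | COc1cc(O)cc(CCc2ccccc2O)c1
A2 | alternative 1 | 4-hydroxybenzyl alcohol | OCc1ccc(O)cc1
A3 | alternative 1 | para-quinone methide (4-methylidenecyclohexa-2,5-dien-1-one) | C=C1C=CC(=O)C=C1
A4 | alternative 2 | 5-{2-[2-(benzyloxy)phenyl]ethyl}-3-methoxycyclohex-2-en-1-one (racemic) | COC1=CC(=O)CC(CCc2ccccc2OCc2ccccc2)C1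
A5 | alternative 2 | 6-[4-(benzyloxy)benzyl]-5-{2-[2-(benzyloxy)phenyl]ethyl}-3-methoxycyclohex-2-en-1-one (racemic, diastereomer mixture) | COC1=CC(=O)C(Cc2ccc(OCc3ccccc3)cc2)C(CCc2ccccc2OCc2ccccc2)C1
A6 | alternative 2 | 4-(benzyloxy)benzyl bromide | BrCc1ccc(OCc2ccccc2)cc1
A7 | alternative 3 | 1-(benzyloxy)-2-[4-(benzyloxy)benzyl]-3-bromo-5-methoxybenzene | COc1cc(Br)c(Cc2ccc(OCc3ccccc3)cc2)c(OCc2ccccc2)c1
A8 | alternative 3 | 1,3-dioxoisoindolin-2-yl 3-[2-(benzyloxy)phenyl]propanoate | O=C(CCc1ccccc1OCc1ccccc1)ON1C(=O)c2ccccc2C1=O
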